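Cuts: the three protecting O-benzyl groups come off first. O1–C2 (ring C) and O1''–C2'' (ring C'') are then cut together, a double retro-oxa-Michael step, to an achiral open bichalcone. After that come both Cα=Cβ alkenes, the C4'–O bond of the diaryl ether and the C6''–O bond.
Enabling feature: rings C and C'' are both β-aryloxy ketones (O1 and O1'' lie β to C4=O and C4''=O). Both C2 centres are S and the C4'–O–C6'' ether insulates them, so one chiral catalyst can close both rings and set both centres in one flask.
Both ketone halves come from one monomer, 2-benzyloxy-6-hydroxy-4-methoxyacetophenone. It is used as such for ring A and after para-hydroxylation for ring A''. Its benzyl group on O5'' blocks closure to the 8''-aryloxy isomer.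
Forward order: rings A, B, A'' and B'' are bought as benzenes. The sequence is ether link, chalcone of the A''/B'' half, chalcone of the A/B half, then ring C and last ring C''.
Stereochemistry: both base-labile C2 centres arise at the end under catalyst control (cinchona thiourea), and only a neutral hydrogenolysis follows.

Key step: step 7

Locants: rings A, C, B (C2–C8a, C1'–C6') belong to the half whose O4' is arylated. Rings A'', C'', B'' (C2''–C8a'', C1'''–C6''') belong to the half that carries the aryloxy group at C6''.
Assumption: the thiourea pseudoenantiomer, quinine- or quinidine-derived, is taken to be the one that delivers oxygen to the Si face of each enone β-carbon (2S).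

Step 1
Reactants: 1 1-(2,6-dihydroxy-4-methoxyphenyl)ethanone
Product: 2 1-[2-(benzyloxy)-6-hydroxy-4-methoxyphenyl]ethanone
Conditions: BnBr (1.05 equiv), K2CO3, acetone, reflux
Reagents that add atoms: benzyl bromide, BrCc1ccccc1
Why: Williamson etherification of one of two equivalent phenols, which should stop at the mono-ether because the remaining ortho-OH is hydrogen-bonded to the acetyl carbonyl and far less nucleophilic.

Step 2
Reactants: 2 1-[2-(benzyloxy)-6-hydroxy-4-methoxyphenyl]ethanone
Product: 4 1-[2-(benzyloxy)-3,6-dihydroxy-4-methoxyphenyl]ethanone, via potassium aryl sulfate 3 (not isolated)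
Conditions: K2S2O8, aq KOH, pyridine, 0 °C to rt; then aq HCl, 80 °C, N2
Reagents that add atoms: potassium peroxodisulfate, [K+].[K+].[O-]S(=O)(=O)OOS(=O)(=O)[O-]
Why: Elbs persulfate oxidation, in which the phenoxide attacks the peroxide O–O bond through its free para carbon (C3, between OBn and OMe) and acid then hydrolyses the aryl sulfate, while the benzyl and methyl ethers are inert to cold alkali and brief dilute acid.

Step 3
Reactants: 4 1-[2-(benzyloxy)-3,6-dihydroxy-4-methoxyphenyl]ethanone; 5 4-fluorobenzaldehyde
Product: 6 4-[3-acetyl-2-(benzyloxy)-4-hydroxy-6-methoxyphenoxy]benzaldehyde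
Conditions: K2CO3, degassed DMF, N2, 100 °C
Reagents that add atoms: none
Why: Nucleophilic aromatic substitution (addition-elimination) on the para-formyl-activated fluoride by the electron-rich C3 phenoxide, while the C6 phenoxide is chelated and conjugated to the acetyl group and the doubly ortho-flanked acetyl group should not enolise under carbonate.

Step 4
Reactants: 6 4-[3-acetyl-2-(benzyloxy)-4-hydroxy-6-methoxyphenoxy]benzaldehyde
Product: 7 1-{2-(benzyloxy)-3-[4-(dimethoxymethyl)phenoxy]-6-hydroxy-4-methoxyphenyl}ethanone
Conditions: HC(OMe)3, p-TsOH·H2O (cat.), CH2Cl2, rt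
Reagents that add atoms: trimethyl orthoformate, COC(OC)OC
Why: Acid-catalysed acetalisation masks the formyl group so that 6 cannot condense with itself in the next step, and the hindered, chelated aryl ketone should not ketalise.

Step 5
Reactants: 7 1-{2-(benzyloxy)-3-[4-(dimethoxymethyl)phenoxy]-6-hydroxy-4-methoxyphenyl}ethanone; 8 4-(benzyloxy)benzaldehyde
Product: 10 4-{2-(benzyloxy)-3-[(E)-3-(4-(benzyloxy)phenyl)acryloyl]-4-hydroxy-6-methoxyphenoxy}benzaldehyde, via chalcone dimethyl acetal 9 (not isolated)
Conditions: KOH, EtOH, rt; then 1 M HCl, THF, 0 °C to rt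
Reagents that add atoms: water, O
Why: Claisen–Schmidt condensation of a 2-hydroxy-4,6-dialkoxyacetophenone with a non-enolisable aldehyde gives the E-enone, and the acidic work-up hydrolyses the aryl dimethyl acetal at a temperature at which such chalcones do not yet cyclise.

Step 6
Reactants: 10 4-{2-(benzyloxy)-3-[(E)-3-(4-(benzyloxy)phenyl)acryloyl]-4-hydroxy-6-methoxyphenoxy}benzaldehyde; 2 1-[2-(benzyloxy)-6-hydroxy-4-methoxyphenyl]ethanone
Product: 11 tri-O-benzyl bichalcone, (E)-1-[2-(benzyloxy)-6-hydroxy-4-methoxyphenyl]-3-[4-(2-(benzyloxy)-3-{(E)-3-[4-(benzyloxy)phenyl]acryloyl}-4-hydroxy-6-methoxyphenoxy)phenyl]prop-2-en-1-one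
Conditions: KOH, EtOH/THF, rt; cold 1 M HCl to pH 4; recrystallisation to remove any cyclised material
Reagents that add atoms: none
Why: A second Claisen–Schmidt condensation, in which only 2 can enolise and only the formyl group of 10 is a good acceptor, because the existing enone is deactivated as its ortho-phenoxide and by its donor aryl group.

Step 7
Reactants: 11 tri-O-benzyl bichalcone
Product: 13 (2S,2''S)-5,5'',4'''-tri-O-benzyl-7,7''-di-O-methyltetrahydrohinokiflavone, via flavanone-chalcone 12 (not isolated)
Conditions: 9-epi-quinine- or 9-epi-quinidine-derived N-[3,5-bis(trifluoromethyl)phenyl]thiourea (20 mol%, pseudoenantiomer giving the 2S,2''S product), toluene (0.01 M), 4 Å MS, rt; cold aq citric acid wash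
Reagents that add atoms: none
Why: Twofold enantioselective intramolecular oxa-Michael addition, the laboratory copy of the chalcone-to-flavanone isomerisation of flavonoid biosynthesis: the quinuclidine nitrogen of the catalyst takes up the proton of the free ortho-phenol while the two thiourea N–H bonds hold the enone carbonyl, the oxygen adds to C-β, and the enol is protonated at C-α. The closest known reaction type is the cinchona thiourea or squaramide catalysed cyclisation of 2'-hydroxychalcones, and of their α-ester-activated relatives, to flavanones. Each ring closes in the 6-endo-trig mode; ring C (O1–C2) should close first, giving 12, because its acceptor bears the weaker donor (4-aryloxyphenyl), and ring C'' (O1''–C2''), whose acceptor bears the stronger 4-benzyloxyphenyl donor and hangs on the more crowded ring A'', should close last. C2 and C2'' are each set by the catalyst alone through delivery of oxygen to the Si face of C-β, since the diaryl ether keeps the two enones out of reach of one another, and because one catalyst acts twice most wrong-face events end in a diastereomer and not in the enantiomer, so the enantiomeric purity of 13 should be higher than that of a single closure. The regioselectivity needed on ring A'' (6''-aryloxy, not 8''-aryloxy) is secured by the benzyl ether on O5'', the oxygen flanked by the aryloxy group, which leaves only the oxygen on the carbon para to C6'' free to attack; on ring A the second ortho oxygen is benzylated as well, so no choice arises. The ortho-benzyloxy groups twist both aroyl groups out of conjugation, which makes closure downhill and its reversal slow, and high dilution together with removal of the amine by a cold acid wash guards against intermolecular addition and against loss of configuration.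

Step 8
Reactants: 13 (2S,2''S)-5,5'',4'''-tri-O-benzyl-7,7''-di-O-methyltetrahydrohinokiflavone
Product: 14 (2S,2''S)-7,7''-di-O-methyltetrahydrohinokiflavone
Conditions: H2 (1 atm), 10% Pd/C, EtOAc/THF, rt
Reagents that add atoms: none
Why: Catalytic hydrogenolysis cleaves the three aryl benzyl ethers faster than the cyclic benzylic C2–O1 and C2''–O1'' bonds, and in the absence of acid or base neither retro-oxa-Michael opening nor enolisation can scramble the two stereocentres.

Compound list
1 | 1-(2,6-dihydroxy-4-methoxyphenyl)ethanone (2',6'-dihydroxy-4'-methoxyacetophenone) | CC(=O)c1c(O)cc(OC)cc1O | starting material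
2 | 1-[2-(benzyloxy)-6-hydroxy-4-methoxyphenyl]ethanone | CC(=O)c1c(O)cc(OC)cc1OCc1ccccc1 | intermediate
3 | potassium 3-acetyl-2-(benzyloxy)-4-hydroxy-6-methoxyphenyl sulfate | CC(=O)c1c(O)cc(OC)c(OS(=O)(=O)[O-])c1OCc1ccccc1.[K+] | intermediate
4 | 1-[2-(benzyloxy)-3,6-dihydroxy-4-methoxyphenyl]ethanone | CC(=O)c1c(O)cc(OC)c(O)c1OCc1ccccc1 | intermediate
5 | 4-fluorobenzaldehyde | O=Cc1ccc(F)cc1 | starting material
6 | 4-[3-acetyl-2-(benzyloxy)-4-hydroxy-6-methoxyphenoxy]benzaldehyde | CC(=O)c1c(O)cc(OC)c(Oc2ccc(C=O)cc2)c1OCc1ccccc1 | intermediate
7 | 1-{2-(benzyloxy)-3-[4-(dimethoxymethyl)phenoxy]-6-hydroxy-4-methoxyphenyl}ethanone | CC(=O)c1c(O)cc(OC)c(Oc2ccc(C(OC)OC)cc2)c1OCc1ccccc1 | intermediate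
8 | 4-(benzyloxy)benzaldehyde | O=Cc1ccc(OCc2ccccc2)cc1 | starting material
9 | (E)-1-{2-(benzyloxy)-3-[4-(dimethoxymethyl)phenoxy]-6-hydroxy-4-methoxyphenyl}-3-[4-(benzyloxy)phenyl]prop-2-en-1-one | COC(OC)c1ccc(Oc2c(OC)cc(O)c(C(=O)/C=C/c3ccc(OCc4ccccc4)cc3)c2OCc2ccccc2)cc1 | intermediate
10 | 4-{2-(benzyloxy)-3-[(E)-3-(4-(benzyloxy)phenyl)acryloyl]-4-hydroxy-6-methoxyphenoxy}benzaldehyde | O=Cc1ccc(Oc2c(OC)cc(O)c(C(=O)/C=C/c3ccc(OCc4ccccc4)cc3)c2OCc2ccccc2)cc1 | intermediate
11 | tri-O-benzyl bichalcone (both enones E, one free ortho-OH on each of rings A and A'') | COc1cc(O)c(C(=O)/C=C/c2ccc(Oc3c(OC)cc(O)c(C(=O)/C=C/c4ccc(OCc5ccccc5)cc4)c3OCc3ccccc3)cc2)c(OCc2ccccc2)c1 | intermediate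
12 | (2S)-5-(benzyloxy)-7-methoxyflavanone whose O4' carries the still open ring A'' chalcone | COc1cc(OCc2ccccc2)c2c(c1)O[C@H](c1ccc(Oc3c(OC)cc(O)c(C(=O)/C=C/c4ccc(OCc5ccccc5)cc4)c3OCc3ccccc3)cc1)CC2=O | intermediate
13 | (2S,2''S)-5,5'',4'''-tri-O-benzyl-7,7''-di-O-methyltetrahydrohinokiflavone | COc1cc(OCc2ccccc2)c2c(c1)O[C@H](c1ccc(Oc3c(OC)cc4c(c3OCc3ccccc3)C(=O)C[C@@H](c3ccc(OCc5ccccc5)cc3)O4)cc1)CC2=O | intermediate
14 | (2S,2''S)-7,7''-di-O-methyltetrahydrohinokiflavone | COc1cc(O)c2c(c1)O[C@H](c1ccc(Oc3c(OC)cc4c(c3O)C(=O)C[C@@H](c3ccc(O)cc3)O4)cc1)CC2=O | target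

Total step count: 8. Longest linear sequence: 8 (steps 1 to 8; compound 2 is used a second time in step 6).

Steps most likely to fail

Step 7. Turnover may be slow on two donor-substituted enones and facial discrimination may be incomplete. Configuration may also erode through reversible ring opening while the amine is present. Wrong-face events give diastereomers that differ only at remote centres and may be hard to remove. The fallback sets out from 11 and comes back at 13, replacing asymmetric catalysis by resolution with recycling. Both rings are closed without stereocontrol (NaOAc, EtOH, reflux) to the tri-O-benzyl biflavanone stereoisomer mixture F1. Compound 13 is taken from it by preparative chromatography on an amylose tris(3,5-dimethylphenylcarbamate) phase. The unwanted isomers are reopened with KOH in EtOH to 11 and sent through again.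

Step 2. The lipophilic phenoxide may convert poorly, and radical pathways of the persulfate may over-oxidise the electron-rich ring. The fallback sets out from 2 and comes back at 4, reaching the para oxygen by way of the quinone oxidation level. Teuber oxidation with (KSO3)2NO in KH2PO4-buffered aqueous acetone should give 2-acetyl-3-(benzyloxy)-5-methoxy-1,4-benzoquinone F2. Shaking this with aqueous Na2S2O4 and EtOAc reduces it to 4.

Step 3. The doubly ortho-flanked phenoxide may attack sluggishly and the hydroquinone dianion may be oxidised by air. Arylation could also occur at the chelated oxygen, and carbonate could induce condensation between acetyl and formyl groups at the temperature needed. The fallback sets out from 4 and comes back at 6, replacing addition-elimination by a copper-catalysed Ullmann-type C–O coupling suited to hindered phenols. The partner is 4-iodobenzaldehyde (CuI, picolinic acid, K3PO4, DMSO, 80 °C, N2). No compound outside the list is made (F0).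

Further compounds
F1 | step 7 | 5,5'',4'''-tri-O-benzyl-7,7''-di-O-methyltetrahydrohinokiflavone as the mixture of its four stereoisomers | COc1cc(OCc2ccccc2)c2c(c1)OC(c1ccc(Oc3c(OC)cc4c(c3OCc3ccccc3)C(=O)CC(c3ccc(OCc5ccccc5)cc3)O4)cc1)CC2=O
F2 | step 2 | 2-acetyl-3-(benzyloxy)-5-methoxy-1,4-benzoquinone | CC(=O)C1=C(OCc2ccccc2)C(=O)C(OC)=CC1=O
F0 | step 3 | none | none
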